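The retrosynthesis first cuts the three O–benzyl bonds of a fully protected depside. It then cuts the bond between the ester oxygen and C1 of ring A, not the acyl C–O bond, giving a ring B benzoic acid and a ring A arylboronic acid.
Enabling feature: the ester oxygen sits on ring A carbon C1, next to the oxygen-bearing carbons C2 and C3. The carbonyl on ring B carbon C1' is crowded by the C2' oxygen and the C6' propyl group, so C1 carries boron and is delivered as an aryl group to the open carboxylate oxygen.
Ring A: C1–B comes from the C1–Br bond of 5-bromovanillin, whose Br/OH/OMe triad maps onto C1/C2/C3. The pentyl chain is cut between its first and second carbon (aldehyde plus butyl Grignard reagent, then deoxygenation).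
Ring B: the carboxyl carbon is cut from C1' (formylation, then oxidation) and the propyl group from C6' (Kumada coupling). The C2' methyl ether is exchanged for benzyl.
Forward: no ring is built, since both benzene rings are bought. Two five-step branches meet in step 11 and one hydrogenolysis ends the route. The target has no stereocentre, and the single racemic carbinol on the way is erased one step later.

Key step: step 11

Remark: ring A is numbered C1 (ester oxygen), C2 and C3 (hydroxyls), C5 (pentyl). Ring B is numbered C1' (carbonyl), C2' (hydroxyl), C4' (methoxy), C6' (propyl). 1-Bromo-3,5-dimethoxybenzene and both Grignard solutions are taken as commercial.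

Step 1
Reactants: 1 5-bromovanillin (3-bromo-4-hydroxy-5-methoxybenzaldehyde)
Product: 3 3-bromo-4,5-dihydroxybenzaldehyde, via chloroaluminium catecholate 2 (not isolated)
Conditions: AlCl3 (1.2 equiv), pyridine (4.5 equiv), CH2Cl2, reflux; then 2 M HCl
Reagents that add atoms: none
Why: Lewis acid O-demethylation of a guaiacol, in which aluminium binds the free phenolate and the neighbouring methoxy oxygen, chloride removes the activated methyl group by SN2 attack, and neither the aldehyde nor the aryl bromide is touched.

Step 2
Reactants: 3 3-bromo-4,5-dihydroxybenzaldehyde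
Product: 4 3,4-bis(benzyloxy)-5-bromobenzaldehyde
Conditions: BnBr (2.5 equiv), K2CO3 (3 equiv), DMF, 60 °C
Reagents that add atoms: benzyl bromide, BrCc1ccccc1
Why: Williamson ether synthesis on both acidic catechol hydroxyls, with benzyl chosen because it survives organometallic, acidic and oxidative copper conditions and leaves at the end under neutral hydrogenolysis.

Step 3
Reactants: 4 3,4-bis(benzyloxy)-5-bromobenzaldehyde; 5 butylmagnesium bromide
Product: 7 racemic 1-[3,4-bis(benzyloxy)-5-bromophenyl]pentan-1-ol, via bromomagnesium alkoxide 6 (not isolated)
Conditions: THF, 0 °C; then sat. aq NH4Cl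
Reagents that add atoms: none
Why: Grignard 1,2-addition to a non-enolisable aryl aldehyde, far faster at 0 °C than bromine–magnesium exchange, giving a carbinol centre that is racemic and is removed in step 4.

Step 4
Reactants: 7 racemic 1-[3,4-bis(benzyloxy)-5-bromophenyl]pentan-1-ol
Product: 8 1,2-bis(benzyloxy)-3-bromo-5-pentylbenzene
Conditions: Et3SiH (3 equiv), TFA (5 equiv), CH2Cl2, 0 °C
Reagents that add atoms: none
Why: Ionic hydrogenation (Kursanov–Parnes reduction), in which protonation and loss of water give a benzylic cation stabilised by the para benzyloxy group that takes hydride from the silane, under conditions that spare the C–Br bond and, at 0 °C and short contact time, the aryl benzyl ethers.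

Step 5
Reactants: 8 1,2-bis(benzyloxy)-3-bromo-5-pentylbenzene
Product: 11 [2,3-bis(benzyloxy)-5-pentylphenyl]boronic acid, via aryllithium 9 (not isolated), via lithium aryltriisopropoxyborate 10 (not isolated)
Conditions: B(OiPr)3 (1.5 equiv), then n-BuLi (1.2 equiv) dropwise, THF–toluene, −78 °C; then 1 M HCl, 0 °C
Reagents that add atoms: triisopropyl borate, CC(C)OB(OC(C)C)OC(C)C; water, O
Why: Bromine–lithium exchange with in situ borate quench and hydrolysis, where the borate already present captures the ortho-benzyloxy aryllithium before it can deprotonate its own benzylic CH2 and rearrange.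

Step 6
Reactants: 12 1-bromo-3,5-dimethoxybenzene; 13 propylmagnesium bromide
Product: 14 1,3-dimethoxy-5-propylbenzene
Conditions: Ni(dppp)Cl2 (2 mol %), Et2O, 0 °C → reflux
Reagents that add atoms: none
Why: Kumada–Corriu cross-coupling (oxidative addition of the aryl bromide to zerovalent nickel, transmetalation, reductive elimination), in which the chelating diphosphine suppresses β-hydride elimination so that the primary propyl group arrives unisomerised.

Step 7
Reactants: 14 1,3-dimethoxy-5-propylbenzene
Product: 16 2,4-dimethoxy-6-propylbenzaldehyde, via iminium dichlorophosphate 15 (not isolated)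
Conditions: POCl3 (1.5 equiv), DMF, 0 → 60 °C; then ice–water
Reagents that add atoms: N,N-dimethylformamide, CN(C)C=O; water, O
Why: Vilsmeier–Haack formylation, in which the chloroiminium ion attacks the position para to one methoxy and ortho to the other (two such sites, equivalent by symmetry) in preference to the site between both methoxy groups, as is usual for 5-alkylresorcinol dimethyl ethers.

Step 8
Reactants: 16 2,4-dimethoxy-6-propylbenzaldehyde
Product: 18 2-hydroxy-4-methoxy-6-propylbenzaldehyde, via dichloroboron chelate 17 (not isolated)
Conditions: BCl3 (1.2 equiv), CH2Cl2, −78 → 0 °C; then H2O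
Reagents that add atoms: none
Why: Chelation-directed ether cleavage, in which BCl3 bridges the formyl oxygen and the ortho methoxy oxygen in a six-membered chelate so that chloride removes only that methyl group, while the C4 methoxy group cannot chelate and stays.

Step 9
Reactants: 18 2-hydroxy-4-methoxy-6-propylbenzaldehyde
Product: 19 2-(benzyloxy)-4-methoxy-6-propylbenzaldehyde
Conditions: BnBr (1.3 equiv), K2CO3 (2 equiv), DMF, 60 °C
Reagents that add atoms: benzyl bromide, BrCc1ccccc1
Why: Williamson ether synthesis, with gentle heating in a dipolar solvent to break the hydrogen bond between the phenol and the formyl group.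

Step 10
Reactants: 19 2-(benzyloxy)-4-methoxy-6-propylbenzaldehyde
Product: 20 2-(benzyloxy)-4-methoxy-6-propylbenzoic acid
Conditions: NaClO2, NaH2PO4, 2-methylbut-2-ene (excess), t-BuOH–H2O, rt
Reagents that add atoms: sodium chlorite, [Na+].[O-]Cl=O
Why: Pinnick oxidation, in which chlorous acid adds to the aldehyde and fragments to the acid, and the alkene scavenges the hypochlorous acid released before it can chlorinate the electron-rich ring.

Step 11
Reactants: 20 2-(benzyloxy)-4-methoxy-6-propylbenzoic acid; 11 [2,3-bis(benzyloxy)-5-pentylphenyl]boronic acid
Product: 21 2,3-bis(benzyloxy)-5-pentylphenyl 2-(benzyloxy)-4-methoxy-6-propylbenzoate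
Conditions: Cu(OTf)2 (40 mol %), urea (1 equiv), 4 Å MS, EtOAc, dry air, 60 °C; 11 (2.5 equiv) added in portions
Reagents that add atoms: none
Why: Chan–Lam oxidative coupling: the carboxylate of 20 binds divalent copper, the aryl group of 11 passes from boron to copper, oxidation by a second divalent copper (air closing the cycle) gives a trivalent copper aryl carboxylate, and C–O reductive elimination joins the carboxylate oxygen to C1 of ring A. The closest known reaction type is the Cu(OTf)2-promoted aerobic O-arylation of benzoic acids with arylboronic acids to phenolic esters, and the triflate salt is preferred to Cu(OAc)2 so that no second carboxylate competes for the aryl group. The bond is made at oxygen, two atoms out from C1' of ring B, so the C2' benzyloxy and C6' propyl groups that shield the carbonyl carbon against addition–elimination hardly reach the reacting centre. No ring closes and no stereocentre arises. The step needs chemoselectivity for the carboxylate among oxygen nucleophiles and site selectivity among the three ring A oxygens: the first holds because all three phenols are benzyl ethers and the acid O–H is the only one left, the second because boron sits only on C1, the carbon marked by bromine since 1. Molecular sieves keep water from converting 11 into a phenol, urea buffers the triflic acid released, and the portionwise excess of 11 compensates for the protodeboronation and homocoupling that its ortho benzyloxy group favours.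

Step 12
Reactants: 21 2,3-bis(benzyloxy)-5-pentylphenyl 2-(benzyloxy)-4-methoxy-6-propylbenzoate
Product: 22 peruvinide C (2,3-dihydroxy-5-pentylphenyl 2-hydroxy-4-methoxy-6-propylbenzoate)
Conditions: H2 (1 atm), Pd/C (10 wt %), EtOAc, rt; filtration under argon
Reagents that add atoms: none
Why: Catalytic hydrogenolysis of the three benzylic C–O bonds in a neutral, non-nucleophilic solvent, which leaves the aryl ester and the methyl ether intact and offers no base to shift the acyl group to the freed C2 hydroxyl.

Compound list
1 | 5-bromovanillin (3-bromo-4-hydroxy-5-methoxybenzaldehyde) | COc1cc(C=O)cc(Br)c1O | starting material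
2 | chloroaluminium catecholate of 3-bromo-4,5-dihydroxybenzaldehyde (pyridine-solvated, drawn without pyridine) | O=Cc1cc(Br)c2O[Al](Cl)Oc2c1 | intermediate
3 | 3-bromo-4,5-dihydroxybenzaldehyde | O=Cc1cc(O)c(O)c(Br)c1 | intermediate
4 | 3,4-bis(benzyloxy)-5-bromobenzaldehyde | O=Cc1cc(Br)c(OCc2ccccc2)c(OCc2ccccc2)c1 | intermediate
5 | butylmagnesium bromide | CCCC[Mg]Br | starting material
6 | bromomagnesium 1-[3,4-bis(benzyloxy)-5-bromophenyl]pentan-1-olate (racemic) | CCCCC(O[Mg]Br)c1cc(Br)c(OCc2ccccc2)c(OCc2ccccc2)c1 | intermediate
7 | 1-[3,4-bis(benzyloxy)-5-bromophenyl]pentan-1-ol (racemic) | CCCCC(O)c1cc(Br)c(OCc2ccccc2)c(OCc2ccccc2)c1 | intermediate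
8 | 1,2-bis(benzyloxy)-3-bromo-5-pentylbenzene | CCCCCc1cc(Br)c(OCc2ccccc2)c(OCc2ccccc2)c1 | intermediate
9 | [2,3-bis(benzyloxy)-5-pentylphenyl]lithium | CCCCCc1cc([Li])c(OCc2ccccc2)c(OCc2ccccc2)c1 | intermediate
10 | lithium [2,3-bis(benzyloxy)-5-pentylphenyl]triisopropoxyborate | [Li+].CCCCCc1cc([B-](OC(C)C)(OC(C)C)OC(C)C)c(OCc2ccccc2)c(OCc2ccccc2)c1 | intermediate
11 | [2,3-bis(benzyloxy)-5-pentylphenyl]boronic acid | CCCCCc1cc(B(O)O)c(OCc2ccccc2)c(OCc2ccccc2)c1 | intermediate
12 | 1-bromo-3,5-dimethoxybenzene | COc1cc(Br)cc(OC)c1 | starting material
13 | propylmagnesium bromide | CCC[Mg]Br | starting material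
14 | 1,3-dimethoxy-5-propylbenzene | CCCc1cc(OC)cc(OC)c1 | intermediate
15 | [(2,4-dimethoxy-6-propylphenyl)methylidene]dimethylammonium dichlorophosphate | CCCc1cc(OC)cc(OC)c1C=[N+](C)C.[O-]P(=O)(Cl)Cl | intermediate
16 | 2,4-dimethoxy-6-propylbenzaldehyde | CCCc1cc(OC)cc(OC)c1C=O | intermediate
17 | dichloro(2-formyl-5-methoxy-3-propylphenoxy)borane (boron chelated by the formyl oxygen, drawn open) | CCCc1cc(OC)cc(OB(Cl)Cl)c1C=O | intermediate
18 | 2-hydroxy-4-methoxy-6-propylbenzaldehyde | CCCc1cc(OC)cc(O)c1C=O | intermediate
19 | 2-(benzyloxy)-4-methoxy-6-propylbenzaldehyde | CCCc1cc(OC)cc(OCc2ccccc2)c1C=O | intermediate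
20 | 2-(benzyloxy)-4-methoxy-6-propylbenzoic acid | CCCc1cc(OC)cc(OCc2ccccc2)c1C(=O)O | intermediate
21 | 2,3-bis(benzyloxy)-5-pentylphenyl 2-(benzyloxy)-4-methoxy-6-propylbenzoate | CCCCCc1cc(OC(=O)c2c(OCc3ccccc3)cc(OC)cc2CCC)c(OCc2ccccc2)c(OCc2ccccc2)c1 | intermediate
22 | peruvinide C (2,3-dihydroxy-5-pentylphenyl 2-hydroxy-4-methoxy-6-propylbenzoate) | CCCCCc1cc(O)c(O)c(OC(=O)c2c(O)cc(OC)cc2CCC)c1 | target

Total step count: 12 (five for ring A, five for ring B, two after convergence). Longest linear sequence: 7 steps (1 → 22 or 12 → 22).

Steps most likely to fail

1. Step 11.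
- Risk: the ortho benzyloxy group may slow aryl transfer from boron to copper. Protodeboronation, oxidative hydroxylation and homocoupling of the boronic acid could then outrun ester formation, as could acid-induced decarboxylation of the electron-rich benzoic acid.
- Fallback: return to normal polarity while keeping the regiochemical marker. Setting out from 11, oxidation with H2O2 and NaOH in THF at 0 °C should give 2,3-bis(benzyloxy)-5-pentylphenol F1, whose only free oxygen is the one on C1.
- F1 and acid 20 are then condensed with trifluoroacetic anhydride in toluene at rt. The mixed anhydride reacts through acylium-like ionisation, which the two ortho substituents and the electron-rich ring favour rather than hinder. The route is rejoined at 21.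

2. Step 5.
- Risk: the aryllithium may abstract a proton from the neighbouring OCH2Ph group and rearrange, n-BuLi may be consumed by the borate, or the C–B bond may be lost by protodeboronation during the acidic work-up.
- Fallback: palladium catalysis in place of an organolithium. Setting out from 8, Miyaura borylation (B2pin2, Pd(dppf)Cl2, KOAc, dioxane, 90 °C) should give 2-[2,3-bis(benzyloxy)-5-pentylphenyl]-4,4,5,5-tetramethyl-1,3,2-dioxaborolane F2.
- Oxidative removal of the pinacol unit (NaIO4, NH4OAc, acetone–water, rt) then returns to the route at 11.

3. Step 4.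
- Risk: acidolysis of a benzyl ether may occur, above all of the crowded central one. The benzylic cation may also eliminate to a styrene that then oligomerises, or it may alkylate a second arene by Friedel–Crafts reaction.
- Fallback: build the chain by olefination and saturate it without acid, which replaces both step 3 and step 4. Setting out from 4, Wittig olefination with the ylide from butyltriphenylphosphonium bromide (NaHMDS, THF, −78 °C → rt) should give 1,2-bis(benzyloxy)-3-bromo-5-[(Z)-pent-1-en-1-yl]benzene F3. It is expected mainly as the Z isomer, and the geometry is of no consequence.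
- Diimide reduction (TsNHNH2, NaOAc, DME–H2O, reflux) saturates the alkene without touching the C–Br or O–benzyl bonds and returns to the route at 8.

Further compounds
F1 | step 11 | 2,3-bis(benzyloxy)-5-pentylphenol | CCCCCc1cc(O)c(OCc2ccccc2)c(OCc2ccccc2)c1
F2 | step 5 | 2-[2,3-bis(benzyloxy)-5-pentylphenyl]-4,4,5,5-tetramethyl-1,3,2-dioxaborolane | CCCCCc1cc(B2OC(C)(C)C(C)(C)O2)c(OCc2ccccc2)c(OCc2ccccc2)c1
F3 | step 4 | 1,2-bis(benzyloxy)-3-bromo-5-[(Z)-pent-1-en-1-yl]benzene | CCC/C=C\c1cc(Br)c(OCc2ccccc2)c(OCc2ccccc2)c1
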